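**Retrosynthetic overview**
1. Target 23 ⇐ one-pot acetal/silyl ether hydrolysis ⇐ CBS reduction at C9 ⇐ ten-membered enone 21.
2. 21 ⇐ four-atom radical ring expansion of cyclohexenone 20: the C8 radical adds to C9=O, C4–C9 cleaves, and loss of PhS• creates C4=C5.
3. 20 ⇐ thionium alkylation (C4–C5 bond) of silyl dienol ether 18 (ring A: C1–C4, C9, C10, C14, C15) with lactone 10 (C5–C8, C11–C13, ester).
4. 10 ⇐ furanone 1 + 1,3-dioxolane 2 + acid chloride 9; 18 ⇐ cyclohexenone 11 + trimethyl orthoformate 12 + formaldehyde.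
5. Ring order: the γ-lactone (from 1) and ring A (from 11) are bought; six-membered ring B forms only transiently; the ten-membered carbocycle is formed last.

Assumption: the SMILES is read as 6R,7S,8R,9S,2′S (germacranolide numbering C1–C15, used throughout), with both ring olefins cis within the ring (1(10)E,4E by CIP); (S)-2-methylbutanoyl chloride is taken as a catalogue compound.

Step 1
Reactants: 1 (S)-5-(hydroxymethyl)furan-2(5H)-one; 2 1,3-dioxolane
Product: 3 (4S,5S)-4-(1,3-dioxolan-2-yl)-5-(hydroxymethyl)oxolan-2-one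
Conditions: Ph2CO (10 mol%), hv (350 nm), neat 2, 0 °C
Reagents that add atoms: none
Why: Benzophenone-sensitised hydrogen abstraction gives the 1,3-dioxolan-2-yl radical, which adds to the butenolide in a Giese conjugate addition anti to the C5 substituent of the furanone, setting C7 trans to C6 and introducing C8 as a masked aldehyde.

Step 2
Reactants: 3 (4S,5S)-4-(1,3-dioxolan-2-yl)-5-(hydroxymethyl)oxolan-2-one
Product: 4 (4S,5S)-4-(1,3-dioxolan-2-yl)-5-[(phenylsulfanyl)methyl]oxolan-2-one
Conditions: PhSSPh, Bu3P, pyridine, 25 °C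
Reagents that add atoms: diphenyl disulfide c1ccc(SSc2ccccc2)cc1
Why: Hata thioetherification converts the primary alcohol into the phenyl sulfide by SN2 displacement of the alkoxyphosphonium ion at a CH2 group, so no stereocenter is touched and no Michael acceptor is yet present to trap the thiol.

Step 3
Reactants: 4 (4S,5S)-4-(1,3-dioxolan-2-yl)-5-[(phenylsulfanyl)methyl]oxolan-2-one
Product: 7 (4S,5S)-4-(1,3-dioxolan-2-yl)-3-methylidene-5-[(phenylsulfanyl)methyl]oxolan-2-one, via Mannich base 5 (not isolated), via ammonium iodide 6 (not isolated)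
Conditions: LiN(SiMe3)2, THF, −78 °C; [CH2=NMe2]I, −78 to 25 °C; MeI, MeOH, 25 °C; NaHCO3 (aq), EtOAc
Reagents that add atoms: dimethyl(methylidene)ammonium iodide C=[N+](C)C.[I-]
Why: Eschenmoser methylenation (lactone enolate Mannich reaction, N-quaternisation, E1cB loss of trimethylamine) installs the exocyclic C11=C13 olefin, and the bicarbonate elimination is too mild to move the double bond into the ring or to epimerise C7.

Step 4
Reactants: 7 (4S,5S)-4-(1,3-dioxolan-2-yl)-3-methylidene-5-[(phenylsulfanyl)methyl]oxolan-2-one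
Product: 8 (2S,3S)-4-methylidene-5-oxo-2-[(phenylsulfanyl)methyl]oxolane-3-carbaldehyde
Conditions: LiBF4, MeCN/H2O (98:2), 25 °C; used at once
Reagents that add atoms: water O
Why: Near-neutral Lewis-acid-assisted acetal hydrolysis frees the C8 aldehyde without enolising it toward C7, so the C7 configuration and the exocyclic methylene survive until the aldehyde is consumed in step 5.

Step 5
Reactants: 8 (2S,3S)-4-methylidene-5-oxo-2-[(phenylsulfanyl)methyl]oxolane-3-carbaldehyde; 9 (S)-2-methylbutanoyl chloride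
Product: 10 chloro[(2S,3S)-4-methylidene-5-oxo-2-[(phenylsulfanyl)methyl]oxolan-3-yl]methyl (2S)-2-methylbutanoate (both epimers at the CHCl carbon)
Conditions: ZnCl2 (5 mol%), CH2Cl2, −20 to 0 °C
Reagents that add atoms: none
Why: ZnCl2-catalysed addition of an acyl chloride across an aldehyde C=O (α-chloroalkyl ester formation) places the (S)-2-methylbutanoate on O8 and a radical-labile C8–Cl bond in one operation without a base that could racemise the acyl group, and the C8 epimer mixture is irrelevant because C8 is reset in step 11.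

Step 6
Reactants: 11 cyclohex-2-en-1-one; 12 trimethyl orthoformate
Product: 15 2-(dimethoxymethyl)cyclohex-2-en-1-one, via silyloxy sulfonium salt 13 (not isolated), via keto sulfonium salt 14 (not isolated)
Conditions: Me2S, TMSOTf, CH2Cl2, −78 °C; 12, −78 to −20 °C; DBU, 25 °C
Reagents that add atoms: none
Why: In this Morita–Baylis–Hillman-type α-functionalisation, sulfide conjugate addition with O-silylation gives a β-sulfonio silyl enol ether that is alkylated at C10 by the dimethoxycarbenium ion (Mukaiyama-type), and E1cB loss of Me2S restores the enone carrying C14 as an acetal.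

Step 7
Reactants: 15 2-(dimethoxymethyl)cyclohex-2-en-1-one
Product: 16 (±)-2-(dimethoxymethyl)-6-(hydroxymethyl)cyclohex-2-en-1-one
Conditions: LiN(i-Pr)2, THF, −78 °C; CH2O (gas from cracked paraformaldehyde), −78 to −40 °C; AcOH
Reagents that add atoms: formaldehyde C=O
Why: Kinetic α′-deprotonation gives the cross-conjugated lithium enolate, whose aldol addition to monomeric formaldehyde attaches C15 at C4, the racemic center created here being erased in step 11.

Step 8
Reactants: 16 (±)-2-(dimethoxymethyl)-6-(hydroxymethyl)cyclohex-2-en-1-one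
Product: 17 (±)-6-({[tert-butyl(dimethyl)silyl]oxy}methyl)-2-(dimethoxymethyl)cyclohex-2-en-1-one
Conditions: TBSCl, imidazole, CH2Cl2, 0 °C
Reagents that add atoms: tert-butyldimethylsilyl chloride CC(C)(C)[Si](C)(C)Cl
Why: Routine silylation of the primary alcohol stops retro-aldol loss of formaldehyde and protects O15 until the last step.

Step 9
Reactants: 17 (±)-6-({[tert-butyl(dimethyl)silyl]oxy}methyl)-2-(dimethoxymethyl)cyclohex-2-en-1-one
Product: 18 {[2-({[tert-butyl(dimethyl)silyl]oxy}methyl)-6-(dimethoxymethyl)cyclohexa-1,5-dien-1-yl]oxy}trimethylsilane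
Conditions: LiN(i-Pr)2, TMSCl (internal quench), THF, −78 °C; used crude
Reagents that add atoms: chlorotrimethylsilane C[Si](C)(C)Cl
Why: Kinetic enolisation at the tertiary α′ carbon with in situ O-silylation gives the tetrasubstituted cross-conjugated silyl dienol ether, the low temperature and immediate trapping suppressing β-elimination of the silyloxy group.

Step 10
Reactants: 10 chloro[(2S,3S)-4-methylidene-5-oxo-2-[(phenylsulfanyl)methyl]oxolan-3-yl]methyl (2S)-2-methylbutanoate; 18 {[2-({[tert-butyl(dimethyl)silyl]oxy}methyl)-6-(dimethoxymethyl)cyclohexa-1,5-dien-1-yl]oxy}trimethylsilane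
Product: 20 chloro[(2S,3S)-2-{[1-({[tert-butyl(dimethyl)silyl]oxy}methyl)-3-(dimethoxymethyl)-2-oxocyclohex-3-en-1-yl](phenylsulfanyl)methyl}-4-methylidene-5-oxooxolan-3-yl]methyl (2S)-2-methylbutanoate (mixture of epimers at C4/C5/C8), via alpha-chloro sulfide 19 (not isolated)
Conditions: NCS, CCl4, 0 to 25 °C; then 18, ZnCl2 (20 mol%), CH2Cl2, −40 to 0 °C
Reagents that add atoms: none
Why: Chlorination α to sulfur and mild Lewis-acid ionisation give a thionium ion that alkylates the silyl enol ether at C4 (Mukaiyama-type α-phenylthioalkylation, an SN1-like process suited to quaternary carbons), the α-chloroalkyl ester and the acetal ionising far less readily, and the new C4 and C5 centers need no control because both are erased in step 11.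

Step 11
Reactants: 20 chloro[(2S,3S)-2-{[1-({[tert-butyl(dimethyl)silyl]oxy}methyl)-3-(dimethoxymethyl)-2-oxocyclohex-3-en-1-yl](phenylsulfanyl)methyl}-4-methylidene-5-oxooxolan-3-yl]methyl (2S)-2-methylbutanoate
Product: 21 (6R,7S,8R)-15-[tert-butyl(dimethyl)silyl]oxy-14,14-dimethoxy-8-[(2S)-2-methylbutanoyloxy]-9-oxogermacra-1(10),4,11(13)-trien-12,6-olide (C1=C10 and C4=C5 both cis within the ring)
Conditions: (Bu3Sn)2 (1.2 equiv), t-BuON=NOt-Bu (20 mol%, portionwise), PhH (0.01 M), 80 °C
Reagents that add atoms: none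
Why: Proposed new method: Bu3Sn• abstracts chlorine to give the nucleophilic α-acyloxyalkyl radical at C8, which adds reversibly (6-exo) to the C9 ketone through a chair in which the ester is equatorial and trans to the C7 substituent because an axial ester would clash with the axial carbon on quaternary C4 (sets 8R), the alkoxy radical then cleaves C4–C9 to the ten-membered enone and the tertiary C4 radical irreversibly expels PhS• to form C4=C5, PhS• regenerating Bu3Sn• from the distannane and equilibrating the new olefin by reversible addition toward the less strained ring-cis geometry while C1=C10 stays cis from ring A, the absence of any hydride donor letting the unproductive reverse scission simply recycle and sparing the α-methylene lactone, and the closest known chemistry is the Dowd–Beckwith ring expansion and its β-stannyl-terminated radical variant.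

Step 12
Reactants: 21 (6R,7S,8R)-15-[tert-butyl(dimethyl)silyl]oxy-14,14-dimethoxy-8-[(2S)-2-methylbutanoyloxy]-9-oxogermacra-1(10),4,11(13)-trien-12,6-olide
Product: 22 (6R,7S,8R,9S)-15-[tert-butyl(dimethyl)silyl]oxy-9-hydroxy-14,14-dimethoxy-8-[(2S)-2-methylbutanoyloxy]germacra-1(10),4,11(13)-trien-12,6-olide
Conditions: (S)-2-methyl-CBS-oxazaborolidine (0.5 equiv), catecholborane, toluene, −78 °C
Reagents that add atoms: none
Why: In this CBS reduction the α-substituted alkenyl side of the enone acts as the large group, so the (S)-catalyst delivers hydride to the face that gives the 9S allylic alcohol (anti to O8) under reagent control, and catecholborane at −78 °C leaves the lactone, ester, acetal and electron-poor methylene untouched.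

Step 13
Reactants: 22 (6R,7S,8R,9S)-15-[tert-butyl(dimethyl)silyl]oxy-9-hydroxy-14,14-dimethoxy-8-[(2S)-2-methylbutanoyloxy]germacra-1(10),4,11(13)-trien-12,6-olide
Product: 23 (6R,7S,8R,9S)-9,15-dihydroxy-8-[(2S)-2-methylbutanoyloxy]-14-oxogermacra-1(10),4,11(13)-trien-12,6-olide (target CNP0331447.11)
Conditions: AcOH/THF/H2O (3:1:1), 25 to 40 °C
Reagents that add atoms: water O
Why: Mild aqueous acid hydrolyses the enal dimethyl acetal and the primary allylic silyl ether in one operation and is too weak to cause acyl migration from O8 to O9, elimination of the β-hydroxy enal or epimerisation.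

**Compound list**
1 | (S)-5-(hydroxymethyl)furan-2(5H)-one | O=C1O[C@H](CO)C=C1 | starting material
2 | 1,3-dioxolane | C1COCO1 | starting material
3 | (4S,5S)-4-(1,3-dioxolan-2-yl)-5-(hydroxymethyl)oxolan-2-one | C1C(=O)O[C@H](CO)[C@H]1C2OCCO2 | intermediate
4 | (4S,5S)-4-(1,3-dioxolan-2-yl)-5-[(phenylsulfanyl)methyl]oxolan-2-one | C1C(=O)O[C@H](CSc2ccccc2)[C@H]1C3OCCO3 | intermediate
5 | (3R,4S,5S)-3-[(dimethylamino)methyl]-4-(1,3-dioxolan-2-yl)-5-[(phenylsulfanyl)methyl]oxolan-2-one (Mannich base) | CN(C)C[C@@H]1C(=O)O[C@H](CSc2ccccc2)[C@H]1C3OCCO3 | intermediate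
6 | {[(3R,4S,5S)-4-(1,3-dioxolan-2-yl)-2-oxo-5-[(phenylsulfanyl)methyl]oxolan-3-yl]methyl}trimethylammonium iodide | C[N+](C)(C)C[C@@H]1C(=O)O[C@H](CSc2ccccc2)[C@H]1C3OCCO3.[I-] | intermediate
7 | (4S,5S)-4-(1,3-dioxolan-2-yl)-3-methylidene-5-[(phenylsulfanyl)methyl]oxolan-2-one | C=C1C(=O)O[C@H](CSc2ccccc2)[C@H]1C3OCCO3 | intermediate
8 | (2S,3S)-4-methylidene-5-oxo-2-[(phenylsulfanyl)methyl]oxolane-3-carbaldehyde | C=C1C(=O)O[C@H](CSc2ccccc2)[C@H]1C=O | intermediate
9 | (S)-2-methylbutanoyl chloride | ClC(=O)[C@@H](C)CC | starting material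
10 | chloro[(2S,3S)-4-methylidene-5-oxo-2-[(phenylsulfanyl)methyl]oxolan-3-yl]methyl (2S)-2-methylbutanoate, both epimers at CHCl | C=C1C(=O)O[C@H](CSc2ccccc2)[C@H]1C(Cl)OC(=O)[C@@H](C)CC | intermediate
11 | cyclohex-2-en-1-one | O=C1C=CCCC1 | starting material
12 | trimethyl orthoformate | COC(OC)OC | starting material
13 | (±)-dimethyl[3-(trimethylsilyloxy)cyclohex-2-en-1-yl]sulfonium triflate | C[S+](C)C1CCCC(O[Si](C)(C)C)=C1.[O-]S(=O)(=O)C(F)(F)F | intermediate
14 | [2-(dimethoxymethyl)-3-oxocyclohexyl]dimethylsulfonium triflate (racemic) | C[S+](C)C1CCCC(=O)C1C(OC)OC.[O-]S(=O)(=O)C(F)(F)F | intermediate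
15 | 2-(dimethoxymethyl)cyclohex-2-en-1-one | O=C1C(C(OC)OC)=CCCC1 | intermediate
16 | (±)-2-(dimethoxymethyl)-6-(hydroxymethyl)cyclohex-2-en-1-one | O=C1C(C(OC)OC)=CCCC1CO | intermediate
17 | (±)-6-({[tert-butyl(dimethyl)silyl]oxy}methyl)-2-(dimethoxymethyl)cyclohex-2-en-1-one | O=C1C(C(OC)OC)=CCCC1CO[Si](C)(C)C(C)(C)C | intermediate
18 | {[2-({[tert-butyl(dimethyl)silyl]oxy}methyl)-6-(dimethoxymethyl)cyclohexa-1,5-dien-1-yl]oxy}trimethylsilane | C[Si](C)(C)OC1=C(CO[Si](C)(C)C(C)(C)C)CCC=C1C(OC)OC | intermediate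
19 | chloro[(2S,3S)-2-[chloro(phenylsulfanyl)methyl]-4-methylidene-5-oxooxolan-3-yl]methyl (2S)-2-methylbutanoate, epimers at both CHCl carbons | C=C1C(=O)O[C@H](C(Cl)Sc2ccccc2)[C@H]1C(Cl)OC(=O)[C@@H](C)CC | intermediate
20 | chloro[(2S,3S)-2-{[1-({[tert-butyl(dimethyl)silyl]oxy}methyl)-3-(dimethoxymethyl)-2-oxocyclohex-3-en-1-yl](phenylsulfanyl)methyl}-4-methylidene-5-oxooxolan-3-yl]methyl (2S)-2-methylbutanoate, mixture at C4/C5/C8 | O=C1C(C(OC)OC)=CCCC1(CO[Si](C)(C)C(C)(C)C)C(Sc2ccccc2)[C@H]3OC(=O)C(=C)[C@@H]3C(Cl)OC(=O)[C@@H](C)CC | intermediate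
21 | (6R,7S,8R)-15-[tert-butyl(dimethyl)silyl]oxy-14,14-dimethoxy-8-[(2S)-2-methylbutanoyloxy]-9-oxogermacra-1(10),4,11(13)-trien-12,6-olide, both ring olefins cis in the ring | C=C1C(=O)O[C@@H]2/C=C(/CO[Si](C)(C)C(C)(C)C)CC/C=C(/C(OC)OC)C(=O)[C@H](OC(=O)[C@@H](C)CC)[C@@H]12 | intermediate
22 | (6R,7S,8R,9S)-15-[tert-butyl(dimethyl)silyl]oxy-9-hydroxy-14,14-dimethoxy-8-[(2S)-2-methylbutanoyloxy]germacra-1(10),4,11(13)-trien-12,6-olide | C=C1C(=O)O[C@@H]2/C=C(/CO[Si](C)(C)C(C)(C)C)CC/C=C(/C(OC)OC)[C@H](O)[C@H](OC(=O)[C@@H](C)CC)[C@@H]12 | intermediate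
23 | (6R,7S,8R,9S)-9,15-dihydroxy-8-[(2S)-2-methylbutanoyloxy]-14-oxogermacra-1(10),4,11(13)-trien-12,6-olide | C=C1C(=O)O[C@@H]2/C=C(/CO)CC/C=C(/C=O)[C@H](O)[C@H](OC(=O)[C@@H](C)CC)[C@@H]12 | target

**Step count and risks**

Total steps: 13. Longest linear sequence: 9 (steps 1–5, then 10–13).

Steps most likely to fail:

1. Step 11 (the proposed ring expansion). The chain may be short with a chloride precursor, the C8 radical may be lost by 1,6-hydrogen transfer from C15 or C3, and C4=C5 may form as a geometric mixture. The fallback uses known reactions and sets out from 20. Zinc insertion into the C8–Cl bond (Zn, LiCl, THF, then TMSCl) with intramolecular Barbier-type addition to the C9 ketone gives the bicyclic tertiary alcohol F1. Chemoselective sulfur oxidation (H2O2, (NH4)6Mo7O24 cat., EtOH) gives the phenyl sulfone F2. Hypoiodite photolysis (PhI(OAc)2, I2, hv, alkoxy-radical β-fragmentation) then cleaves C4–C9 with loss of the sulfonyl radical, and the route is rejoined at 21.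

2. Step 10 (thionium alkylation). It joins a quaternary to a tertiary carbon, the α-chloro sulfide can lose HCl to a vinyl sulfide, and the enal acetal of 18 may ionise. The fallback sets out from 10 and swaps the halogenative activation for a Pummerer sequence. mCPBA (1 equiv, −78 °C) gives the sulfoxide F3. TFAA with 2,6-lutidine gives the α-trifluoroacetoxy sulfide F4, a storable thionium precursor. F4 is coupled with 18 under ZnCl2 catalysis at −40 °C, and the route is rejoined at 20.

3. Step 12 (CBS reduction). The conformational bias of the ten-membered ring and the branched C8 side may oppose the catalyst. The fallback sets out from 21 and uses substrate control followed by inversion. Luche reduction (NaBH4, CeCl3·7H2O, MeOH, −78 °C) is run first, and if it gives the (9R)-alcohol F5, that epimer is inverted by a Mitsunobu reaction with chloroacetic acid (PPh3, DIAD) to the (9S)-chloroacetate F6. The chloroacetate is removed selectively with thiourea/NaHCO3 in EtOH, and the route is rejoined at 22.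

**Further compounds**
F1 | step 11 | bicyclic tertiary alcohol from C8–C9 closure of 20 (9-hydroxy, 5-phenylsulfanyl, ring B closed; C4/C5/C8/C9 as formed) | OC12C(C(OC)OC)=CCCC1(CO[Si](C)(C)C(C)(C)C)C(Sc3ccccc3)[C@H]4OC(=O)C(=C)[C@@H]4C2OC(=O)[C@@H](C)CC
F2 | step 11 | phenyl sulfone of F1 | OC12C(C(OC)OC)=CCCC1(CO[Si](C)(C)C(C)(C)C)C(S(=O)(=O)c3ccccc3)[C@H]4OC(=O)C(=C)[C@@H]4C2OC(=O)[C@@H](C)CC
F3 | step 10 | sulfoxide of 10 (both sulfur epimers) | C=C1C(=O)O[C@H](CS(=O)c2ccccc2)[C@H]1C(Cl)OC(=O)[C@@H](C)CC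
F4 | step 10 | α-trifluoroacetoxy sulfide from Pummerer rearrangement of F3 | C=C1C(=O)O[C@H](C(OC(=O)C(F)(F)F)Sc2ccccc2)[C@H]1C(Cl)OC(=O)[C@@H](C)CC
F5 | step 12 | (9R)-epimer of 22 | C=C1C(=O)O[C@@H]2/C=C(/CO[Si](C)(C)C(C)(C)C)CC/C=C(/C(OC)OC)[C@@H](O)[C@H](OC(=O)[C@@H](C)CC)[C@@H]12
F6 | step 12 | (9S)-chloroacetate of 22 | C=C1C(=O)O[C@@H]2/C=C(/CO[Si](C)(C)C(C)(C)C)CC/C=C(/C(OC)OC)[C@H](OC(=O)CCl)[C@H](OC(=O)[C@@H](C)CC)[C@@H]12
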